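## Retrosynthetic overview
1. The only ring of the target, the δ-lactone, is closed last: the O5–C1 bond is made by a light-driven E-to-Z isomerisation and lactonisation of an acyclic E-enoate once the C5/C6 acetonide is unmasked.
2. C2=C3 comes from a Wittig reaction on a C3 aldehyde, itself made by anti-Markovnikov Wacker oxidation of a C3=C4 vinyl group.
3. C10 is set by Felkin–Anh reduction of a C10 ketone under control of C11 (from methyl (R)-lactate); C8=C9 comes from a Wittig reaction of a C8 aldehyde with a lactate-derived keto-ylide.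
4. The C8 aldehyde, the C3=C4 vinyl group and the C5, C6, C7 stereocentres (galactose C4, C3, C2) are released together by Bernet–Vasella fragmentation of 6-iodo-diacetone-D-galactose.

Assumption: atom labels C1–C12 follow the target (lactone carbonyl C1, ring CH–O C5, methyl C12); methyl (R)-lactate and 1,2:3,4-di-O-isopropylidene-α-D-galactopyranose are bought.

## Route

Step 1
Reactants: 1 methyl (2R)-2-hydroxypropanoate (methyl (R)-lactate)
Product: 2 methyl (2R)-2-[(tert-butyldimethylsilyl)oxy]propanoate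
Conditions: TBSCl, imidazole, DMF, 0 °C to rt
Reagents that add atoms: tert-butyldimethylsilyl chloride, CC(C)(C)[Si](C)(C)Cl
Why: Imidazole-promoted silylation of the only hydroxyl leaves the stereocentre (future C11) untouched and installs the bulky, non-chelating group that later enforces Felkin–Anh control.

Step 2
Reactants: 2 methyl (2R)-2-[(tert-butyldimethylsilyl)oxy]propanoate
Product: 3 (3R)-3-[(tert-butyldimethylsilyl)oxy]-1-(triphenyl-λ5-phosphanylidene)butan-2-one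
Conditions: Ph3PCH3Br (2.2 equiv), n-BuLi (2.1 equiv), THF, −78 to 0 °C; then 2, −78 °C to rt
Reagents that add atoms: methyltriphenylphosphonium bromide, C[P+](c1ccccc1)(c1ccccc1)c1ccccc1.[Br-]
Why: C-acylation of methylenetriphenylphosphorane by the ester (ylide acylation, the second equivalent of ylide deprotonating the acylphosphonium salt) gives the stabilised keto-ylide, and the cold conditions leave the α-silyloxy centre unracemised.

Step 3
Reactants: 4 1,2:3,4-di-O-isopropylidene-α-D-galactopyranose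
Product: 5 6-deoxy-6-iodo-1,2:3,4-di-O-isopropylidene-α-D-galactopyranose
Conditions: iodine, PPh3, imidazole, toluene, 80 °C
Reagents that add atoms: iodine, [I][I]
Why: Garegg–Samuelsson (Appel-type) iodination converts the single free primary hydroxyl into the iodide with both acetonides intact.

Step 4
Reactants: 5 6-deoxy-6-iodo-1,2:3,4-di-O-isopropylidene-α-D-galactopyranose; 3 (3R)-3-[(tert-butyldimethylsilyl)oxy]-1-(triphenyl-λ5-phosphanylidene)butan-2-one
Product: 7 (2R,4E,6S)-2-[(tert-butyldimethylsilyl)oxy]-6-[(4R,5S)-2,2-dimethyl-5-vinyl-1,3-dioxolan-4-yl]-6-hydroxyhex-4-en-3-one, via alpha-hydroxy enal 6 (not isolated)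
Conditions: Zn dust (acid-activated), THF/H2O 4:1, sonication, 40 °C; decant from Zn; then 3, rt
Reagents that add atoms: none
Why: Bernet–Vasella reductive fragmentation (zinc insertion into the carbon–iodine bond, β-elimination of the ring oxygen, collapse of the anomeric alkoxide with loss of acetone) unveils the C8 aldehyde and the C3=C4 vinyl group while galactose C2, C3 and C4 become C7, C6 and C5 unchanged, and the stabilised ylide then olefinates the aldehyde in the same flask (Wittig reaction) to give the E-enone.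

Step 5
Reactants: 7 (2R,4E,6S)-2-[(tert-butyldimethylsilyl)oxy]-6-[(4R,5S)-2,2-dimethyl-5-vinyl-1,3-dioxolan-4-yl]-6-hydroxyhex-4-en-3-one
Product: 8 (2R,4E,6S)-2-[(tert-butyldimethylsilyl)oxy]-6-[(4R,5S)-2,2-dimethyl-5-vinyl-1,3-dioxolan-4-yl]-6-methoxyhex-4-en-3-one
Conditions: Me3OBF4, 1,8-bis(dimethylamino)naphthalene, 4 Å molecular sieves, CH2Cl2, 0 °C to rt
Reagents that add atoms: trimethyloxonium tetrafluoroborate, C[O+](C)C.F[B-](F)(F)F
Why: Meerwein-salt O-methylation under non-basic conditions etherifies the only free hydroxyl (C7) without γ-deprotonation of the enone, so C7 keeps its galactose-derived configuration.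

Step 6
Reactants: 8 (2R,4E,6S)-2-[(tert-butyldimethylsilyl)oxy]-6-[(4R,5S)-2,2-dimethyl-5-vinyl-1,3-dioxolan-4-yl]-6-methoxyhex-4-en-3-one
Product: 9 [(4S,5S)-5-[(1S,2E,5R)-5-[(tert-butyldimethylsilyl)oxy]-1-methoxy-4-oxohex-2-en-1-yl]-2,2-dimethyl-1,3-dioxolan-4-yl]acetaldehyde
Conditions: PdCl2(PhCN)2 (10 mol%), CuCl2·2H2O (10 mol%), AgNO2 (5 mol%), O2 (1 atm), t-BuOH/MeNO2 15:1, rt
Reagents that add atoms: dioxygen, O=O
Why: Nitrite-modified anti-Markovnikov Wacker oxidation puts the oxygen on the terminal carbon of the vinyl group (the allylic C–O bond steers it to C3), while the electron-poor enone alkene does not bind divalent palladium.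

Step 7
Reactants: 9 [(4S,5S)-5-[(1S,2E,5R)-5-[(tert-butyldimethylsilyl)oxy]-1-methoxy-4-oxohex-2-en-1-yl]-2,2-dimethyl-1,3-dioxolan-4-yl]acetaldehyde
Product: 10 methyl (2E)-4-[(4S,5S)-5-[(1S,2E,5R)-5-[(tert-butyldimethylsilyl)oxy]-1-methoxy-4-oxohex-2-en-1-yl]-2,2-dimethyl-1,3-dioxolan-4-yl]but-2-enoate
Conditions: Ph3P=CHCO2Me, CH2Cl2, rt
Reagents that add atoms: methyl (triphenyl-λ5-phosphanylidene)acetate, COC(=O)C=P(c1ccccc1)(c1ccccc1)c1ccccc1
Why: Wittig olefination with the ester-stabilised ylide is selective for the aldehyde over the enone ketone and gives the E-enoate, whose geometry is corrected in the last step.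

Step 8
Reactants: 10 methyl (2E)-4-[(4S,5S)-5-[(1S,2E,5R)-5-[(tert-butyldimethylsilyl)oxy]-1-methoxy-4-oxohex-2-en-1-yl]-2,2-dimethyl-1,3-dioxolan-4-yl]but-2-enoate
Product: 11 methyl (2E)-4-[(4S,5S)-5-[(1S,2E,4R,5R)-5-[(tert-butyldimethylsilyl)oxy]-4-hydroxy-1-methoxyhex-2-en-1-yl]-2,2-dimethyl-1,3-dioxolan-4-yl]but-2-enoate
Conditions: LiBH(s-Bu)3 (1.1 equiv), THF, −78 °C; aq. NH4Cl
Reagents that add atoms: none
Why: Felkin–Anh (polar) 1,2-reduction in which the bulky hydride attacks anti to the non-chelating α-silyloxy group of C11 sets C10 as R (syn to C11), and at −78 °C the enoate ester is not reduced.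

Step 9
Reactants: 11 methyl (2E)-4-[(4S,5S)-5-[(1S,2E,4R,5R)-5-[(tert-butyldimethylsilyl)oxy]-4-hydroxy-1-methoxyhex-2-en-1-yl]-2,2-dimethyl-1,3-dioxolan-4-yl]but-2-enoate
Product: 13 methyl (2E)-4-[(4S,5S)-5-[(1S,2E,4R,5R)-4,5-diacetoxy-1-methoxyhex-2-en-1-yl]-2,2-dimethyl-1,3-dioxolan-4-yl]but-2-enoate, via diol 12 (not isolated)
Conditions: HF·pyridine, pyridine, THF, 0 °C to rt; then Ac2O, DMAP (cat.), same flask, rt
Reagents that add atoms: acetic anhydride, CC(=O)OC(C)=O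
Why: Fluoride desilylation frees the C11 hydroxyl and DMAP-catalysed acylation then acetylates both secondary alcohols in the same flask while the acetonide keeps O5 and O6 masked, so only C10 and C11 carry acetates.

Step 10
Reactants: 13 methyl (2E)-4-[(4S,5S)-5-[(1S,2E,4R,5R)-4,5-diacetoxy-1-methoxyhex-2-en-1-yl]-2,2-dimethyl-1,3-dioxolan-4-yl]but-2-enoate
Product: 16 (6S)-6-[(1S,2S,3E,5R,6R)-5,6-diacetoxy-1-hydroxy-2-methoxyhept-3-en-1-yl]-5,6-dihydro-2H-pyran-2-one (target), via E-enoate diol 14 (not isolated), via Z-enoate diol 15 (not isolated)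
Conditions: Sc(OTf)3 (10 mol%), thioxanthen-9-one (10 mol%), MeCN/H2O 20:1, 0.01 M, 405 nm LEDs, 30 °C, argon
Reagents that add atoms: none
Why: Proposed new method: Sc(OTf)3 in wet MeCN first hydrolyses the cis-acetonide, and its coordination to the ester carbonyl is then expected to lower the enoate triplet energy into reach of thioxanthone (about 65 kcal/mol), so that 405 nm light drives contra-thermodynamic E-to-Z isomerisation of the conjugated alkene only (the isolated C8=C9 alkene and the acetates lie too high to be sensitised); the Z-isomer is drained irreversibly by Lewis-acid-catalysed six-membered lactonisation through O5 (O6 could only close a seven-membered ring and stays free), with no stereocentre formed or touched; the closest known reaction types are Lewis-acid-assisted photochemical E/Z isomerisation of conjugated esters and ultraviolet E/Z isomerisation–lactonisation of δ-hydroxy enoates.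

## Compound list
1 | methyl (2R)-2-hydroxypropanoate (methyl (R)-lactate) | C[C@@H](O)C(=O)OC | starting material
2 | methyl (2R)-2-[(tert-butyldimethylsilyl)oxy]propanoate | C[C@@H](O[Si](C)(C)C(C)(C)C)C(=O)OC | intermediate
3 | (3R)-3-[(tert-butyldimethylsilyl)oxy]-1-(triphenyl-λ5-phosphanylidene)butan-2-one | C[C@@H](O[Si](C)(C)C(C)(C)C)C(=O)C=P(c1ccccc1)(c1ccccc1)c1ccccc1 | intermediate
4 | 1,2:3,4-di-O-isopropylidene-α-D-galactopyranose | O1[C@H](O2)[C@H](OC2(C)C)[C@@H](O3)[C@@H](OC3(C)C)[C@H]1CO | starting material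
5 | 6-deoxy-6-iodo-1,2:3,4-di-O-isopropylidene-α-D-galactopyranose | O1[C@H](O2)[C@H](OC2(C)C)[C@@H](O3)[C@@H](OC3(C)C)[C@H]1C[I] | intermediate
6 | 5,6-dideoxy-3,4-O-isopropylidene-L-arabino-hex-5-enose (aldehyde C8, free hydroxyl on C7, vinyl C4=C3) | O=C[C@H](O)[C@@H](O1)[C@@H](OC1(C)C)C=C | intermediate (not isolated)
7 | (2R,4E,6S)-2-[(tert-butyldimethylsilyl)oxy]-6-[(4R,5S)-2,2-dimethyl-5-vinyl-1,3-dioxolan-4-yl]-6-hydroxyhex-4-en-3-one | O[C@@H](/C=C/C(=O)[C@@H](C)O[Si](C)(C)C(C)(C)C)[C@@H](O1)[C@@H](OC1(C)C)C=C | intermediate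
8 | (2R,4E,6S)-2-[(tert-butyldimethylsilyl)oxy]-6-[(4R,5S)-2,2-dimethyl-5-vinyl-1,3-dioxolan-4-yl]-6-methoxyhex-4-en-3-one | CO[C@@H](/C=C/C(=O)[C@@H](C)O[Si](C)(C)C(C)(C)C)[C@@H](O1)[C@@H](OC1(C)C)C=C | intermediate
9 | [(4S,5S)-5-[(1S,2E,5R)-5-[(tert-butyldimethylsilyl)oxy]-1-methoxy-4-oxohex-2-en-1-yl]-2,2-dimethyl-1,3-dioxolan-4-yl]acetaldehyde | CO[C@@H](/C=C/C(=O)[C@@H](C)O[Si](C)(C)C(C)(C)C)[C@@H](O1)[C@@H](OC1(C)C)CC=O | intermediate
10 | methyl (2E)-4-[(4S,5S)-5-[(1S,2E,5R)-5-[(tert-butyldimethylsilyl)oxy]-1-methoxy-4-oxohex-2-en-1-yl]-2,2-dimethyl-1,3-dioxolan-4-yl]but-2-enoate | CO[C@@H](/C=C/C(=O)[C@@H](C)O[Si](C)(C)C(C)(C)C)[C@@H](O1)[C@@H](OC1(C)C)C/C=C/C(=O)OC | intermediate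
11 | methyl (2E)-4-[(4S,5S)-5-[(1S,2E,4R,5R)-5-[(tert-butyldimethylsilyl)oxy]-4-hydroxy-1-methoxyhex-2-en-1-yl]-2,2-dimethyl-1,3-dioxolan-4-yl]but-2-enoate | CO[C@@H](/C=C/[C@@H](O)[C@@H](C)O[Si](C)(C)C(C)(C)C)[C@@H](O1)[C@@H](OC1(C)C)C/C=C/C(=O)OC | intermediate
12 | methyl (2E)-4-[(4S,5S)-5-[(1S,2E,4R,5R)-4,5-dihydroxy-1-methoxyhex-2-en-1-yl]-2,2-dimethyl-1,3-dioxolan-4-yl]but-2-enoate | CO[C@@H](/C=C/[C@@H](O)[C@@H](C)O)[C@@H](O1)[C@@H](OC1(C)C)C/C=C/C(=O)OC | intermediate (not isolated)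
13 | methyl (2E)-4-[(4S,5S)-5-[(1S,2E,4R,5R)-4,5-diacetoxy-1-methoxyhex-2-en-1-yl]-2,2-dimethyl-1,3-dioxolan-4-yl]but-2-enoate | CO[C@@H](/C=C/[C@@H](OC(C)=O)[C@@H](C)OC(C)=O)[C@@H](O1)[C@@H](OC1(C)C)C/C=C/C(=O)OC | intermediate
14 | methyl (2E,5S,6S,7S,8E,10R,11R)-10,11-diacetoxy-5,6-dihydroxy-7-methoxydodeca-2,8-dienoate | CO[C@@H](/C=C/[C@@H](OC(C)=O)[C@@H](C)OC(C)=O)[C@@H](O)[C@@H](O)C/C=C/C(=O)OC | intermediate (not isolated)
15 | methyl (2Z,5S,6S,7S,8E,10R,11R)-10,11-diacetoxy-5,6-dihydroxy-7-methoxydodeca-2,8-dienoate | CO[C@@H](/C=C/[C@@H](OC(C)=O)[C@@H](C)OC(C)=O)[C@@H](O)[C@@H](O)C/C=C\C(=O)OC | intermediate (not isolated)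
16 | (6S)-6-[(1S,2S,3E,5R,6R)-5,6-diacetoxy-1-hydroxy-2-methoxyhept-3-en-1-yl]-5,6-dihydro-2H-pyran-2-one | CO[C@@H](/C=C/[C@@H](OC(C)=O)[C@@H](C)OC(C)=O)[C@@H](O)[C@@H]1CC=CC(=O)O1 | target

## Step count and risk
Total steps: 10. Longest linear sequence: 9 steps (from 1 through steps 1, 2 and 4–10); the galactose branch from 4 is 8 steps.

Three steps most likely to fail:

Step 4 (fragmentation and olefination of an unprotected α-hydroxy aldehyde). Zinc insertion into the hindered iodide may be slow, and 6 can undergo α-ketol isomerisation or epimerise at C7 before the ylide traps it. Fallback: put the methyl ether in place before the ring is opened. Setting out from 5, acidic methanolysis (AcCl, MeOH, reflux) removes both acetonides and gives methyl 6-deoxy-6-iodo-α-D-galactopyranoside F1. 2,2-Dimethoxypropane with TsOH in acetone re-forms only the cis-3,4-acetonide, giving methyl 6-deoxy-6-iodo-3,4-O-isopropylidene-α-D-galactopyranoside F2. MeI with Ag2O methylates O2 to give methyl 6-deoxy-6-iodo-3,4-O-isopropylidene-2-O-methyl-α-D-galactopyranoside F3. Zn in THF/H2O then releases the more robust α-methoxy aldehyde 5,6-dideoxy-3,4-O-isopropylidene-2-O-methyl-L-arabino-hex-5-enose F4, and Wittig reaction with 3 comes back to the route at 8.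

Step 6 (aldehyde-selective Wacker oxidation). The methyl ketone may form instead, or the β-alkoxy aldehyde may eliminate. Fallback: reduce the ketone first and replace the oxidation by hydroboration. Setting out from 8, LiBH(s-Bu)3 at −78 °C gives (2R,3R,4E,6S)-2-[(tert-butyldimethylsilyl)oxy]-6-[(4R,5S)-2,2-dimethyl-5-vinyl-1,3-dioxolan-4-yl]-6-methoxyhex-4-en-3-ol F5. 9-BBN followed by NaBO3·4H2O hydroborates only the terminal alkene and gives 2-[(4S,5S)-5-[(1S,2E,4R,5R)-5-[(tert-butyldimethylsilyl)oxy]-4-hydroxy-1-methoxyhex-2-en-1-yl]-2,2-dimethyl-1,3-dioxolan-4-yl]ethan-1-ol F6. TEMPO with PhI(OAc)2 oxidises the primary alcohol selectively to [(4S,5S)-5-[(1S,2E,4R,5R)-5-[(tert-butyldimethylsilyl)oxy]-4-hydroxy-1-methoxyhex-2-en-1-yl]-2,2-dimethyl-1,3-dioxolan-4-yl]acetaldehyde F7, and Wittig reaction with Ph3P=CHCO2Me comes back to the route at 11.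

Step 10 (the proposed new photochemical ring closure). Energy transfer to the Lewis-acid-bound aliphatic enoate may be too slow, or Sc(OTf)3 may trigger oxa-Michael addition of O6 or ionisation of the allylic acetate. Fallback with known chemistry (conjugate addition, lactonisation, selenoxide elimination): setting out from 13, PhSeSePh reduced with NaBH4 in EtOH and buffered with AcOH adds benzeneselenol to the enoate to give methyl 4-[(4S,5S)-5-[(1S,2E,4R,5R)-4,5-diacetoxy-1-methoxyhex-2-en-1-yl]-2,2-dimethyl-1,3-dioxolan-4-yl]-3-(phenylselanyl)butanoate F8 (both C3 epimers). Aqueous AcOH (80%, 40 °C) removes the acetonide and the saturated hydroxy ester lactonises to (6S)-6-[(1S,2S,3E,5R,6R)-5,6-diacetoxy-1-hydroxy-2-methoxyhept-3-en-1-yl]-4-(phenylselanyl)oxan-2-one F9. H2O2 in CH2Cl2/pyridine at 0 °C to rt oxidises selenium, and syn-elimination toward the carbonyl comes back to the route at 16.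

Further compounds
F1 | step 4 | methyl 6-deoxy-6-iodo-α-D-galactopyranoside | O1[C@H](OC)[C@H](O)[C@@H](O)[C@@H](O)[C@H]1C[I]
F2 | step 4 | methyl 6-deoxy-6-iodo-3,4-O-isopropylidene-α-D-galactopyranoside | O1[C@H](OC)[C@H](O)[C@@H](O2)[C@@H](OC2(C)C)[C@H]1C[I]
F3 | step 4 | methyl 6-deoxy-6-iodo-3,4-O-isopropylidene-2-O-methyl-α-D-galactopyranoside | O1[C@H](OC)[C@H](OC)[C@@H](O2)[C@@H](OC2(C)C)[C@H]1C[I]
F4 | step 4 | 5,6-dideoxy-3,4-O-isopropylidene-2-O-methyl-L-arabino-hex-5-enose | O=C[C@H](OC)[C@@H](O1)[C@@H](OC1(C)C)C=C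
F5 | step 6 | (2R,3R,4E,6S)-2-[(tert-butyldimethylsilyl)oxy]-6-[(4R,5S)-2,2-dimethyl-5-vinyl-1,3-dioxolan-4-yl]-6-methoxyhex-4-en-3-ol | CO[C@@H](/C=C/[C@@H](O)[C@@H](C)O[Si](C)(C)C(C)(C)C)[C@@H](O1)[C@@H](OC1(C)C)C=C
F6 | step 6 | 2-[(4S,5S)-5-[(1S,2E,4R,5R)-5-[(tert-butyldimethylsilyl)oxy]-4-hydroxy-1-methoxyhex-2-en-1-yl]-2,2-dimethyl-1,3-dioxolan-4-yl]ethan-1-ol | CO[C@@H](/C=C/[C@@H](O)[C@@H](C)O[Si](C)(C)C(C)(C)C)[C@@H](O1)[C@@H](OC1(C)C)CCO
F7 | step 6 | [(4S,5S)-5-[(1S,2E,4R,5R)-5-[(tert-butyldimethylsilyl)oxy]-4-hydroxy-1-methoxyhex-2-en-1-yl]-2,2-dimethyl-1,3-dioxolan-4-yl]acetaldehyde | CO[C@@H](/C=C/[C@@H](O)[C@@H](C)O[Si](C)(C)C(C)(C)C)[C@@H](O1)[C@@H](OC1(C)C)CC=O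
F8 | step 10 | methyl 4-[(4S,5S)-5-[(1S,2E,4R,5R)-4,5-diacetoxy-1-methoxyhex-2-en-1-yl]-2,2-dimethyl-1,3-dioxolan-4-yl]-3-(phenylselanyl)butanoate | CO[C@@H](/C=C/[C@@H](OC(C)=O)[C@@H](C)OC(C)=O)[C@@H](O1)[C@@H](OC1(C)C)CC(CC(=O)OC)[Se]c1ccccc1
F9 | step 10 | (6S)-6-[(1S,2S,3E,5R,6R)-5,6-diacetoxy-1-hydroxy-2-methoxyhept-3-en-1-yl]-4-(phenylselanyl)oxan-2-one | CO[C@@H](/C=C/[C@@H](OC(C)=O)[C@@H](C)OC(C)=O)[C@@H](O)[C@@H]1CC(CC(=O)O1)[Se]c1ccccc1
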